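**Retrosynthetic overview**
- The aldehyde is removed first: Vilsmeier–Haack formylation at the only free α-position of 2-nonadecyl-1H-pyrrole.
- The nonadecyl chain comes from reductive deoxygenation of 2-nonadecanoylpyrrole with NaBH4 in hot 2-propanol.
- The ketone comes from C2-acylation of pyrrolylmagnesium bromide with nonadecanoyl chloride.
- No ring is formed: the pyrrole ring is bought intact and substituted at C2, then at C5.

Assumption: the target has no stereocenter and no stereogenic double bond, so the SMILES defines one achiral compound; pyrrole and nonadecanoyl chloride are taken as catalogue chemicals.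

**Step 1**
Reactants: 1 1H-pyrrole; 2 nonadecanoyl chloride
Product: 4 1-(1H-pyrrol-2-yl)nonadecan-1-one, via pyrrolylmagnesium bromide 3 (not isolated)
Conditions: 1 (2 equiv), EtMgBr (2 equiv), Et2O/toluene, 0 °C to rt; then 2 (1 equiv), toluene, −40 to 0 °C; aq NH4Cl
Reagents that add atoms: none
Why: C-acylation of a pyrrole Grignard reagent, in which the tight N–Mg bond in ether/toluene steers the acid chloride to C2 and the deactivated 2-acylpyrrole does not react a second time.

**Step 2**
Reactants: 4 1-(1H-pyrrol-2-yl)nonadecan-1-one
Product: 7 2-nonadecyl-1H-pyrrole, via carbinol 5 (not isolated), via azafulvene 6 (not isolated)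
Conditions: NaBH4 (5 equiv, in portions), i-PrOH, reflux, 24 h
Reagents that add atoms: none
Why: Reductive deoxygenation of a 2-acylpyrrole, in which the carbinol from hydride addition ionises in hot basic alcohol to the azafulvene and a second hydride adds to it, so the transient racemic carbinol centre is erased.

**Step 3**
Reactants: 7 2-nonadecyl-1H-pyrrole
Product: 9 5-nonadecyl-1H-pyrrole-2-carbaldehyde (target), via iminium chloride 8 (not isolated)
Conditions: POCl3 (1.1 equiv), DMF (1.2 equiv), ClCH2CH2Cl, 0 °C to rt; then 2 M aq NaOH, 60 °C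
Reagents that add atoms: N,N-dimethylformamide, CN(C)C=O (formyl carbon); water, O (carbonyl oxygen, delivered on hydrolysis)
Why: Vilsmeier–Haack formylation, in which the chloroiminium electrophile attacks the free, most electron-rich α-position (C5) of the 2-alkylpyrrole and aqueous base hydrolyses the iminium salt to the aldehyde.

**Compound list**
1 | 1H-pyrrole | c1cc[nH]c1 | starting material
2 | nonadecanoyl chloride | CCCCCCCCCCCCCCCCCCC(=O)Cl | starting material
3 | 1H-pyrrol-1-ylmagnesium bromide (pyrrolylmagnesium bromide, formed in the flask) | Br[Mg]n1cccc1 | intermediate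
4 | 1-(1H-pyrrol-2-yl)nonadecan-1-one | CCCCCCCCCCCCCCCCCCC(=O)c1ccc[nH]1 | intermediate
5 | 1-(1H-pyrrol-2-yl)nonadecan-1-ol (racemic carbinol, formed in the flask) | CCCCCCCCCCCCCCCCCCC(O)c1ccc[nH]1 | intermediate
6 | 2-nonadecylidene-2H-pyrrole (azafulvene, formed in the flask, geometry not defined) | CCCCCCCCCCCCCCCCCCC=C1C=CC=N1 | intermediate
7 | 2-nonadecyl-1H-pyrrole | CCCCCCCCCCCCCCCCCCCc1ccc[nH]1 | intermediate
8 | N-methyl-N-[(5-nonadecyl-1H-pyrrol-2-yl)methylidene]methanaminium chloride (formed in the flask) | CCCCCCCCCCCCCCCCCCCc1ccc(C=[N+](C)C)[nH]1.[Cl-] | intermediate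
9 | 5-nonadecyl-1H-pyrrole-2-carbaldehyde | CCCCCCCCCCCCCCCCCCCc1ccc(C=O)[nH]1 | target

**Totals**
Total step count: 3. Longest linear sequence: 3 steps.

**Steps most likely to fail, with fallbacks**

Step 1 is the most likely to fail, because the ambident pyrrolyl Grignard reagent can give N-acyl and 3-acyl products alongside the wanted ketone. The fallback sets out from 2 and comes back at 4. Compound 2 is treated with pyridine-2-thiol and Et3N in CH2Cl2 at 0 °C to give S-pyridin-2-yl nonadecanethioate F1. F1 is then added to pyrrolylmagnesium bromide 3 in toluene at −78 °C and the mixture is quenched with dilute aq HCl. Chelation of magnesium between the pyridine nitrogen and the thioester carbonyl delivers the acyl group cleanly to C2, giving ketone 4.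

Step 2 is next, because the reduction can stall at the carbinol or the azafulvene can be trapped by a second pyrrole. The fallback sets out from 4 and comes back at 7, and replaces hydride deoxygenation by a Wolff–Kishner reduction. Ketone 4 is condensed with N2H4·H2O in diethylene glycol at 130 °C to give (1-(1H-pyrrol-2-yl)nonadecylidene)hydrazine F2. F2 is then heated with KOH to 200 °C with removal of water (Huang-Minlon variant) and loses dinitrogen to give 7. The pyrrole ring tolerates the strong base.

Step 3 is the least risky, but the acid-sensitive alkylpyrrole may oligomerise or formylate partly at a β-position. The fallback sets out from 7 and comes back at 9, and replaces electrophilic substitution by directed lithiation.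
- Compound 7 is protected with Boc2O and catalytic DMAP in MeCN to give tert-butyl 2-nonadecyl-1H-pyrrole-1-carboxylate F3.
- Lithium 2,2,6,6-tetramethylpiperidide in THF at −78 °C removes the C5 proton next to the carbamate, giving tert-butyl 2-lithio-5-nonadecyl-1H-pyrrole-1-carboxylate F4.
- F4 is quenched with DMF and then water to give tert-butyl 2-formyl-5-nonadecyl-1H-pyrrole-1-carboxylate F5.
- Thermolysis of F5 neat at 180 °C removes the carbamate and gives 9.

**Further compounds**
F1 | step 1 | S-pyridin-2-yl nonadecanethioate | CCCCCCCCCCCCCCCCCCC(=O)Sc1ccccn1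
F2 | step 2 | (1-(1H-pyrrol-2-yl)nonadecylidene)hydrazine | CCCCCCCCCCCCCCCCCCC(=NN)c1ccc[nH]1
F3 | step 3 | tert-butyl 2-nonadecyl-1H-pyrrole-1-carboxylate | CCCCCCCCCCCCCCCCCCCc1cccn1C(=O)OC(C)(C)C
F4 | step 3 | tert-butyl 2-lithio-5-nonadecyl-1H-pyrrole-1-carboxylate | CCCCCCCCCCCCCCCCCCCc1ccc([Li])n1C(=O)OC(C)(C)C
F5 | step 3 | tert-butyl 2-formyl-5-nonadecyl-1H-pyrrole-1-carboxylate | CCCCCCCCCCCCCCCCCCCc1ccc(C=O)n1C(=O)OC(C)(C)C
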